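**Plan**
- Retrosynthesis: (i) the acyl C–O bond of the C3 ester is cut to give trans-alcohol 10 and Z-acid 16; (ii) the C3a–C3 bond of ring B (the dihydrofuran) is cut to give iodoarene aldehyde 8; (iii) the O1–C2 ether bond is cut to give iodophenol 5 and allylic alcohol 4.
- Enabling feature: C3 is a secondary carbinol carbon bonded only to C2 and to ring-A carbon C3a, and C3a is ortho to the ether oxygen O1. With O1–C2 in place, the chain C3a–C7a–O1–C2–C3 puts an aryl–metal at C3a (from a C–I bond) in reach of an aldehyde at C3, so one 5-exo carbonyl addition closes ring B and creates the C3–O stereocentre next to C2.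
- Forward: prenol → Sharpless epoxide → isopropenyl carbinol 4 → Mitsunobu ether 6 → aldehyde 8 → Ni/Cr ring closure to 10 (ring B onto ring A) → esterification with 16, which is made from crotonaldehyde in 4 steps.
- Stereochemistry: C2 (R) comes from the Sharpless epoxidation followed by SN2 inversion in the Mitsunobu step. C3 (S, trans to isopropenyl) comes from 1,2-induction by C2 in the ring closure. The Z alkene comes from (Z)-2-iodobut-2-en-1-ol, with retention through iodine–lithium exchange and carboxylation.

Key step: step 7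

Remark: 1, 5, 11 and the reagents named under Conditions are taken as commercial; the target is the 2,3-trans isomer and its acyl group is the Z (angelate-type) isomer, methyl cis to the ester carbonyl.

**Step 1**
Reactants: 1 3-methylbut-2-en-1-ol (prenol)
Product: 2 [(2R)-3,3-dimethyloxiran-2-yl]methanol
Conditions: Ti(OiPr)4 (5 mol%), D-(−)-diisopropyl tartrate (6 mol%), t-BuOOH, 4 Å MS, CH2Cl2, −20 °C
Reagents that add atoms: tert-butyl hydroperoxide, CC(C)(C)OO
Why: Sharpless asymmetric epoxidation of a primary allylic alcohol; the titanium–D-tartrate complex delivers oxygen to the alkene face that gives the 2R epoxide (the L-tartrate gives 2S), which fixes the carbon that becomes C2.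

**Step 2**
Reactants: 2 [(2R)-3,3-dimethyloxiran-2-yl]methanol
Product: 3 tert-butyl{[(2R)-3,3-dimethyloxiran-2-yl]methoxy}dimethylsilane
Conditions: TBSCl, imidazole, CH2Cl2, 0 °C to rt
Reagents that add atoms: tert-butyldimethylsilyl chloride, CC(C)(C)[Si](C)(C)Cl
Why: Routine silylation of the primary alcohol, which leaves the epoxide and its stereocentre untouched.

**Step 3**
Reactants: 3 tert-butyl{[(2R)-3,3-dimethyloxiran-2-yl]methoxy}dimethylsilane
Product: 4 (2S)-1-[(tert-butyldimethylsilyl)oxy]-3-methylbut-3-en-2-ol
Conditions: Et2Al(TMP) (from Et2AlCl and LiTMP), toluene, 0 °C; then H2O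
Reagents that add atoms: none
Why: Aluminium-amide-promoted isomerisation of an epoxide to an allylic alcohol: syn β-elimination takes a proton from a methyl group and cleaves the C–O bond of the gem-dimethyl carbon, so the C2–O bond and its configuration are kept (the descriptor changes from R to S only because the CIP priorities change).

**Step 4**
Reactants: 4 (2S)-1-[(tert-butyldimethylsilyl)oxy]-3-methylbut-3-en-2-ol; 5 1-(4-hydroxy-3-iodophenyl)ethan-1-one
Product: 6 1-[4-({(2R)-1-[(tert-butyldimethylsilyl)oxy]-3-methylbut-3-en-2-yl}oxy)-3-iodophenyl]ethan-1-one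
Conditions: PPh3, DIAD, toluene, 0 °C to rt
Reagents that add atoms: none
Why: Mitsunobu etherification; the acidic phenol displaces the oxyphosphonium group of the secondary allylic alcohol by SN2 with inversion (S to R), which sets C2 of the target.

**Step 5**
Reactants: 6 1-[4-({(2R)-1-[(tert-butyldimethylsilyl)oxy]-3-methylbut-3-en-2-yl}oxy)-3-iodophenyl]ethan-1-one
Product: 7 1-(4-{[(2R)-1-hydroxy-3-methylbut-3-en-2-yl]oxy}-3-iodophenyl)ethan-1-one
Conditions: HF·pyridine, THF/pyridine, 0 °C to rt
Reagents that add atoms: none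
Why: Fluoride cleavage of a primary silyl ether under buffered conditions that do not touch the aryl ketone, the aryl iodide or the allylic aryl ether.

**Step 6**
Reactants: 7 1-(4-{[(2R)-1-hydroxy-3-methylbut-3-en-2-yl]oxy}-3-iodophenyl)ethan-1-one
Product: 8 (2R)-2-(4-acetyl-2-iodophenoxy)-3-methylbut-3-enal
Conditions: Dess–Martin periodinane, NaHCO3, CH2Cl2, 0 °C; filtered through a short silica pad and used at once
Reagents that add atoms: none
Why: Dess–Martin oxidation is fast, amine-free and buffered, so the α-aryloxy β,γ-unsaturated aldehyde should form without enolisation at C2.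

**Step 7**
Reactants: 8 (2R)-2-(4-acetyl-2-iodophenoxy)-3-methylbut-3-enal
Product: 10 1-[(2R,3S)-3-hydroxy-2-(prop-1-en-2-yl)-2,3-dihydro-1-benzofuran-5-yl]ethan-1-one, via arylchromium dichloride 9 (not isolated)
Conditions: CrCl2 (5 equiv), NiCl2 (1 mol%), degassed DMF, 0.02 M, rt; then H2O
Reagents that add atoms: none
Why: Zerovalent nickel (formed from NiCl2 by CrCl2) inserts into the C3a–I bond and passes the aryl group to trivalent chromium, and the arylchromium 9 then adds to the aldehyde carbon C3 (intramolecular Nozaki–Hiyama–Kishi reaction; the closest precedent is the Ni/Cr-mediated aryl iodide–aldehyde cyclisation to benzo-fused five-membered carbinols). Ring B closes in the 5-exo-trig mode by C3a–C3 bond formation, the carbonyl oxygen ending up exocyclic as the C3 oxygen. The new stereocentre C3 is controlled by C2 (1,2-induction): in the compact five-membered transition state the chromium-bound oxygen should turn to the face of the small C2–H and away from the isopropenyl group, so the 2,3-trans (3S) alcohol is expected as the major isomer. The step needs chemoselectivity for the aldehyde over the aryl methyl ketone, which the weakly basic organochromium reagent provides, and survival of the allylic aryl ether, which the low nickel loading and the much faster insertion into C–I should secure. It also needs C2 to keep its configuration: the medium is neutral, aprotic and amine-free, so enolisation of 8 towards the conjugated enal is not triggered.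

**Step 8**
Reactants: 11 (2E)-but-2-enal (crotonaldehyde)
Product: 12 (2Z)-2-iodobut-2-enal
Conditions: I2, K2CO3, DMAP (20 mol%), THF/H2O 1:1, rt
Reagents that add atoms: iodine, II
Why: α-Iodination of an enal by amine conjugate addition, iodination of the enolate and elimination (Baylis–Hillman-type mechanism), which gives the isomer with the formyl group trans to methyl, that is iodine cis to methyl.

**Step 9**
Reactants: 12 (2Z)-2-iodobut-2-enal
Product: 13 (2Z)-2-iodobut-2-en-1-ol
Conditions: NaBH4, CeCl3·7H2O, MeOH, 0 °C
Reagents that add atoms: none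
Why: Luche 1,2-reduction of the enal, which leaves the alkenyl iodide and the alkene geometry unchanged.

**Step 10**
Reactants: 13 (2Z)-2-iodobut-2-en-1-ol
Product: 15 (2Z)-2-(hydroxymethyl)but-2-enoic acid, via dilithio alkenyl alkoxide 14 (not isolated)
Conditions: t-BuLi (3.1 equiv), Et2O, −78 °C; CO2 (g), −78 to 0 °C; aq. HCl
Reagents that add atoms: carbon dioxide, O=C=O
Why: O-Deprotonation and iodine–lithium exchange give a configurationally stable alkenyllithium that is carboxylated with retention, so the carboxyl group takes the place of iodine cis to the methyl group (Z, angelate-type geometry).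

**Step 11**
Reactants: 15 (2Z)-2-(hydroxymethyl)but-2-enoic acid
Product: 16 (2Z)-2-[(acetyloxy)methyl]but-2-enoic acid
Conditions: Ac2O, pyridine, CH2Cl2, 0 °C to rt; aqueous work-up at pH 3
Reagents that add atoms: acetic anhydride, CC(=O)OC(C)=O
Why: Routine O-acetylation of the primary allylic alcohol; any mixed anhydride at the carboxyl group is hydrolysed at work-up, and pyridine is too weak a nucleophile to add to the β-methyl acrylate.

**Step 12**
Reactants: 10 1-[(2R,3S)-3-hydroxy-2-(prop-1-en-2-yl)-2,3-dihydro-1-benzofuran-5-yl]ethan-1-one; 16 (2Z)-2-[(acetyloxy)methyl]but-2-enoic acid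
Product: 18 (2R,3S)-5-acetyl-2-(prop-1-en-2-yl)-2,3-dihydro-1-benzofuran-3-yl (2Z)-2-[(acetyloxy)methyl]but-2-enoate (the target), via mixed anhydride 17 (not isolated)
Conditions: 2,4,6-trichlorobenzoyl chloride, Et3N, toluene, 0 °C to rt; then 10, toluene, 50 °C (no DMAP)
Reagents that add atoms: none
Why: Yamaguchi-type mixed-anhydride esterification, in which the alcohol attacks the less hindered enoyl carbonyl and the C3–O bond is not broken (3S retained); leaving out the nucleophilic amine catalyst, as is done for angelate esters, should avoid conjugate addition that would isomerise the Z alkene or displace the allylic acetate.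

**Compound list**
1 | 3-methylbut-2-en-1-ol (prenol) | CC(C)=CCO | starting material
2 | [(2R)-3,3-dimethyloxiran-2-yl]methanol | OC[C@H]1OC1(C)C | intermediate
3 | tert-butyl{[(2R)-3,3-dimethyloxiran-2-yl]methoxy}dimethylsilane | CC(C)(C)[Si](C)(C)OC[C@H]1OC1(C)C | intermediate
4 | (2S)-1-[(tert-butyldimethylsilyl)oxy]-3-methylbut-3-en-2-ol | CC(C)(C)[Si](C)(C)OC[C@H](C(C)=C)O | intermediate
5 | 1-(4-hydroxy-3-iodophenyl)ethan-1-one | CC(=O)c1ccc(O)c(I)c1 | starting material
6 | 1-[4-({(2R)-1-[(tert-butyldimethylsilyl)oxy]-3-methylbut-3-en-2-yl}oxy)-3-iodophenyl]ethan-1-one | CC(C)(C)[Si](C)(C)OC[C@@H](C(C)=C)Oc1ccc(C(C)=O)cc1I | intermediate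
7 | 1-(4-{[(2R)-1-hydroxy-3-methylbut-3-en-2-yl]oxy}-3-iodophenyl)ethan-1-one | OC[C@@H](C(C)=C)Oc1ccc(C(C)=O)cc1I | intermediate
8 | (2R)-2-(4-acetyl-2-iodophenoxy)-3-methylbut-3-enal | O=C[C@@H](C(C)=C)Oc1ccc(C(C)=O)cc1I | intermediate
9 | {5-acetyl-2-[(2R)-3-methyl-1-oxobut-3-en-2-yl]oxyphenyl}chromium dichloride (arylchromium, trivalent chromium; not isolated) | O=C[C@@H](C(C)=C)Oc1ccc(C(C)=O)cc1[Cr](Cl)Cl | intermediate
10 | 1-[(2R,3S)-3-hydroxy-2-(prop-1-en-2-yl)-2,3-dihydro-1-benzofuran-5-yl]ethan-1-one (2,3-trans) | C=C(C)[C@H]1Oc2ccc(C(C)=O)cc2[C@@H]1O | intermediate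
11 | (2E)-but-2-enal (crotonaldehyde) | C/C=C/C=O | starting material
12 | (2Z)-2-iodobut-2-enal | C/C=C(\I)C=O | intermediate
13 | (2Z)-2-iodobut-2-en-1-ol | C/C=C(\I)CO | intermediate
14 | lithium 2-lithiobut-2-en-1-olate, lithium on C2 cis to the methyl group (not isolated) | C/C=C(\[Li])CO[Li] | intermediate
15 | (2Z)-2-(hydroxymethyl)but-2-enoic acid | C/C=C(\C(=O)O)CO | intermediate
16 | (2Z)-2-[(acetyloxy)methyl]but-2-enoic acid | C/C=C(\C(=O)O)COC(C)=O | intermediate
17 | (2Z)-2-[(acetyloxy)methyl]but-2-enoic 2,4,6-trichlorobenzoic anhydride (not isolated) | C/C=C(\C(=O)OC(=O)c1c(Cl)cc(Cl)cc1Cl)COC(C)=O | intermediate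
18 | (2R,3S)-5-acetyl-2-(prop-1-en-2-yl)-2,3-dihydro-1-benzofuran-3-yl (2Z)-2-[(acetyloxy)methyl]but-2-enoate | C=C(C)[C@H]1Oc2ccc(C(C)=O)cc2[C@@H]1OC(=O)/C(=C\C)COC(C)=O | target

**Step count**
Total step count: 12. Longest linear sequence: 8 steps (steps 1–7 and 12).

**Steps most likely to fail**

Step 7. Two processes may go wrong. Aldehyde 8 may enolise at C2 on the Lewis-acidic chromium salts, which pulls the double bond into conjugation and destroys the stereocentre before the slow nickel/chromium cycle consumes it. Facial selectivity at C3 may also be only moderate. The fallback masks the alkene as its hydrate for the ring closure. Setting out from 7, Mukaiyama hydration (Co(acac)2, PhSiH3, O2, i-PrOH) should give the diol 1-(4-{[(2S)-1,3-dihydroxy-3-methylbutan-2-yl]oxy}-3-iodophenyl)ethan-1-one F1. Dess–Martin oxidation of its primary alcohol gives (2R)-2-(4-acetyl-2-iodophenoxy)-3-hydroxy-3-methylbutanal F2, which has no β,γ-double bond to move into conjugation and a bulkier C2 substituent for 1,2-induction. The same CrCl2/NiCl2 cyclisation gives the trans-diol 1-[(2S,3S)-3-hydroxy-2-(2-hydroxypropan-2-yl)-2,3-dihydro-1-benzofuran-5-yl]ethan-1-one F3. Only its secondary alcohol is acylated with 16 under the conditions of step 12, to give (2S,3S)-5-acetyl-2-(2-hydroxypropan-2-yl)-2,3-dihydro-1-benzofuran-3-yl (2Z)-2-[(acetyloxy)methyl]but-2-enoate F4. Dehydration of the tertiary alcohol with the Burgess reagent (toluene, 50 °C) then forms the isopropenyl group, and the route is rejoined at 18.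

Step 12. The acyl unit may isomerise from Z to E, or lose its allylic acetate, while the carboxyl group is activated; on warming, the benzylic C3–O bond may ionise with elimination to the benzofuran. The fallback forms the ester through the C3–O bond with the carboxylate as nucleophile, so the acid is never activated. Setting out from 10, Mitsunobu inversion with 4-nitrobenzoic acid (PPh3, DIAD, THF) gives the cis ester (2R,3R)-5-acetyl-2-(prop-1-en-2-yl)-2,3-dihydro-1-benzofuran-3-yl 4-nitrobenzoate F5. Methanolysis (K2CO3, MeOH) gives the cis-alcohol 1-[(2R,3R)-3-hydroxy-2-(prop-1-en-2-yl)-2,3-dihydro-1-benzofuran-5-yl]ethan-1-one F6. A second Mitsunobu reaction, now with acid 16, inverts C3 again and arrives at 18. The same last reaction would also take any cis-alcohol F6 formed as the minor isomer in step 7 on to 18.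

Step 4. The activated allylic alcohol may be attacked at the methylene terminus (SN2′), or may ionise and eliminate, instead of undergoing clean SN2 displacement. The fallback puts the aryloxy group on the same carbon by epoxide opening. Setting out from epoxide 3 and phenol 5 (Cs2CO3, DMF, 90 °C), the phenoxide should attack the secondary epoxide carbon with inversion, since the fully substituted carbon is closed to SN2. This gives the tertiary alcohol 1-[4-({(2S)-1-[(tert-butyldimethylsilyl)oxy]-3-hydroxy-3-methylbutan-2-yl}oxy)-3-iodophenyl]ethan-1-one F7. Dehydration with the Burgess reagent (toluene, 50 °C) then gives 6, where the route is rejoined.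

**Further compounds**
F1 | step 7 | 1-(4-{[(2S)-1,3-dihydroxy-3-methylbutan-2-yl]oxy}-3-iodophenyl)ethan-1-one | OC[C@@H](C(C)(C)O)Oc1ccc(C(C)=O)cc1I
F2 | step 7 | (2R)-2-(4-acetyl-2-iodophenoxy)-3-hydroxy-3-methylbutanal | O=C[C@@H](C(C)(C)O)Oc1ccc(C(C)=O)cc1I
F3 | step 7 | 1-[(2S,3S)-3-hydroxy-2-(2-hydroxypropan-2-yl)-2,3-dihydro-1-benzofuran-5-yl]ethan-1-one | CC(C)(O)[C@H]1Oc2ccc(C(C)=O)cc2[C@@H]1O
F4 | step 7 | (2S,3S)-5-acetyl-2-(2-hydroxypropan-2-yl)-2,3-dihydro-1-benzofuran-3-yl (2Z)-2-[(acetyloxy)methyl]but-2-enoate | CC(C)(O)[C@H]1Oc2ccc(C(C)=O)cc2[C@@H]1OC(=O)/C(=C\C)COC(C)=O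
F5 | step 12 | (2R,3R)-5-acetyl-2-(prop-1-en-2-yl)-2,3-dihydro-1-benzofuran-3-yl 4-nitrobenzoate | C=C(C)[C@H]1Oc2ccc(C(C)=O)cc2[C@H]1OC(=O)c3ccc([N+](=O)[O-])cc3
F6 | step 12 | 1-[(2R,3R)-3-hydroxy-2-(prop-1-en-2-yl)-2,3-dihydro-1-benzofuran-5-yl]ethan-1-one | C=C(C)[C@H]1Oc2ccc(C(C)=O)cc2[C@H]1O
F7 | step 4 | 1-[4-({(2S)-1-[(tert-butyldimethylsilyl)oxy]-3-hydroxy-3-methylbutan-2-yl}oxy)-3-iodophenyl]ethan-1-one | CC(C)(C)[Si](C)(C)OC[C@@H](C(C)(C)O)Oc1ccc(C(C)=O)cc1I
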